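Both arenes of the target are the same unit: a catechol (O on C1 and C2) whose C3 is bonded to the quaternary carbon of a 1,2,2-trimethylcyclopentane and whose C5 carries the methyl or bridging CH2. The bridge is cut first, so one monomer serves twice. The benzene ring is then opened at C1–C2 and C1–C6. C2 and its oxygen map onto an alkoxycarbene carbon, C1 and its oxygen onto a CO ligand, and C3–C6 onto a diene. Irradiating a (Z)-dienyl(methoxy)carbene pentacarbonylchromium complex therefore assembles the whole, already differentiated, catechol ring in one operation. The complex bears the (S)-cyclopentyl group, taken from (−)-camphoric acid, next to the carbene carbon.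

Key step: step 9

Assumption: both [C@@] centres of the target read as (S) (aryl > CMe2 > CH2 > CH3), which calls for the levorotatory (1S,3R) enantiomer of camphoric acid. CO ligands on chromium are written as Cr=C=O.

Step 1
Reactants: 1 (1S,3R)-(−)-camphoric acid (cis-1,2,2-trimethylcyclopentane-1,3-dicarboxylic acid)
Product: 2 dimethyl (1S,3R)-1,2,2-trimethylcyclopentane-1,3-dicarboxylate
Conditions: MeI (2.5 equiv), K2CO3 (2.5 equiv), DMF, rt
Reagents that add atoms: iodomethane, CI
Why: Carboxylate O-alkylation (SN2 at MeI) takes place away from the acyl carbons, so the shielded C1 carboxyl is esterified as readily as the C3 carboxyl and no stereocentre is touched.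

Step 2
Reactants: 2 dimethyl (1S,3R)-1,2,2-trimethylcyclopentane-1,3-dicarboxylate
Product: 3 (1R,3S)-3-(methoxycarbonyl)-2,2,3-trimethylcyclopentane-1-carboxylic acid
Conditions: KOH (1.1 equiv), MeOH–H2O, reflux; then aq HCl
Reagents that add atoms: potassium hydroxide, [K+].[OH-]
Why: Site-selective saponification (BAc2) reaches only the secondary ester, because the tertiary ester lies between two quaternary carbons, and any epimerisation next to the new acid is harmless since that carbon becomes CH2 in step 3.

Step 3
Reactants: 3 (1R,3S)-3-(methoxycarbonyl)-2,2,3-trimethylcyclopentane-1-carboxylic acid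
Product: 6 methyl (1S)-1,2,2-trimethylcyclopentane-1-carboxylate, via acid chloride 4 (not isolated), via thiohydroxamate ester 5 (not isolated)
Conditions: (COCl)2, cat. DMF, CH2Cl2, rt, concentrate; then sodium pyridine-2-thione N-oxide (1.1 equiv), cat. DMAP, t-BuSH (5 equiv), toluene, W lamp, reflux
Reagents that add atoms: none
Why: Barton reductive decarboxylation fragments the O-acyl thiohydroxamate in a radical chain to CO2 and a secondary ring radical, which takes hydrogen from the thiol, while the quaternary (S)-centre is not part of the radical site.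

Step 4
Reactants: 6 methyl (1S)-1,2,2-trimethylcyclopentane-1-carboxylate
Product: 7 (1S)-1,2,2-trimethylcyclopentane-1-carboxylic acid
Conditions: LiI (5 equiv), pyridine, reflux; then aq HCl
Reagents that add atoms: none
Why: SN2-type ester dealkylation lets iodide attack the open O-methyl carbon, which bypasses the acyl carbon that hydroxide cannot reach.

Step 5
Reactants: 7 (1S)-1,2,2-trimethylcyclopentane-1-carboxylic acid; 8 2-methylprop-1-en-1-ylmagnesium bromide (commercial THF solution)
Product: 10 3-methyl-1-[(1S)-1,2,2-trimethylcyclopentyl]but-2-en-1-one, via acid chloride 9 (not isolated)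
Conditions: (COCl)2, cat. DMF, CH2Cl2, rt, concentrate; then 8 (1.2 equiv), CuI (10 mol %), THF, −30 → 0 °C
Reagents that add atoms: none
Why: Copper-catalysed acylation of a Grignard reagent should stop at the ketone, because its carbonyl is flanked by a quaternary carbon and its β-carbon is disubstituted, which slows both 1,2- and 1,4-overaddition.

Step 6
Reactants: 10 3-methyl-1-[(1S)-1,2,2-trimethylcyclopentyl]but-2-en-1-one
Product: 12 (1Z)-3-methyl-1-[(1S)-1,2,2-trimethylcyclopentyl]buta-1,3-dien-1-yl trifluoromethanesulfonate (OTf cis to isopropenyl), via potassium dienolate 11 (not isolated)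
Conditions: KHMDS (1.1 equiv), THF, −78 °C; then PhNTf2 (1.2 equiv), −78 → 0 °C
Reagents that add atoms: N-phenylbis(trifluoromethanesulfonimide), O=S(=O)(N(c1ccccc1)S(=O)(=O)C(F)(F)F)C(F)(F)F
Why: In this vinylogous enolisation followed by O-triflation only γ-hydrogens are available, and allylic strain between the cyclopentyl group and the (Z)-methyl holds the enone s-cis, so the dienolate oxygen should end up cis to the isopropenyl group and be fixed there as the enol triflate.

Step 7
Reactants: 12 (1Z)-dienyl triflate
Product: 13 trimethyl{(1Z)-3-methyl-1-[(1S)-1,2,2-trimethylcyclopentyl]buta-1,3-dien-1-yl}stannane (Sn cis to isopropenyl)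
Conditions: (Me3Sn)2 (1.2 equiv), Pd(PPh3)4 (5 mol %), LiCl (6 equiv), THF, reflux
Reagents that add atoms: hexamethylditin, C[Sn](C)(C)[Sn](C)(C)C
Why: Palladium-catalysed stannylation of an enol triflate (Stille-type oxidative addition, Sn–Sn transmetalation, reductive elimination) is stereoretentive at the alkene, and the retained isomer is also the less strained one.

Step 8
Reactants: 13 (1Z)-dienylstannane; 14 chromium hexacarbonyl
Product: 17 pentacarbonyl{(2Z)-1-methoxy-4-methyl-2-[(1S)-1,2,2-trimethylcyclopentyl]penta-2,4-dien-1-ylidene}chromium(0), via dienyllithium 15 (not isolated), via lithium acylchromate 16 (not isolated)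
Conditions: MeLi (1.0 equiv), THF, −78 → −30 °C; cannulate onto 14, Et2O, 0 °C → rt; evaporate; MeOTf (1.5 equiv), CH2Cl2, 0 °C
Reagents that add atoms: methyl trifluoromethanesulfonate, COS(=O)(=O)C(F)(F)F
Why: In this Fischer carbene synthesis, tin–lithium exchange gives a configurationally stable alkenyllithium that adds to a sterically remote CO ligand, and the hard methylating agent then alkylates the acylate oxygen.

Step 9
Reactants: 17 (2Z)-dienyl(methoxy)carbene pentacarbonylchromium complex
Product: 20 2-methoxy-5-methyl-3-[(1S)-1,2,2-trimethylcyclopentyl]phenol, via chromium-bound dienylketene 18 (not isolated), via cyclohexadienone 19 (not isolated)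
Conditions: hν (450 W medium-pressure Hg lamp, Pyrex), CO (1 atm), THF, rt
Reagents that add atoms: none
Why: Irradiation into the metal-to-ligand charge-transfer band moves a cis CO ligand onto the carbene carbon and gives the chromium-bound methoxy(dienyl)ketene 18, which creates the C(OMe)–C(=O) bond. The ketene C=C and the two diene C=C bonds form a hexatriene that closes thermally by disrotatory 6π electrocyclisation, the ketene carbon bonding to the unsubstituted terminal CH2 to close the six-membered carbocycle as dienone 19, whose enolisation to phenol 20 makes the sequence irreversible. The closest known reaction type is the photochemical carbonylative benzannulation of dienyl(alkoxy)carbene chromium complexes to ortho-alkoxyphenols, which shares its last stages with the Dötz benzannulation. No stereocentre is created, and the quaternary (S)-carbon, which bears no hydrogen and lies outside the reacting π system, is carried through unchanged. The step needs the carbene carbon and the isopropenyl group on the same side of the central alkene, which the substrate secures because the cyclopentyl group avoids the isopropenyl group, so that even light-induced E/Z interconversion drains into the reactive isomer; the placing of OMe beside the cyclopentyl-bearing carbon and of OH beside the free CH follows from the origin of the two carbons and cannot be reversed. The CO atmosphere collects the Cr(CO)4 fragment as Cr(CO)6 and keeps it from binding the new arene.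

Step 10
Reactants: 20 2-methoxy-5-methyl-3-[(1S)-1,2,2-trimethylcyclopentyl]phenol (about two fifths of the material)
Product: 21 2-methoxy-5-methyl-3-[(1S)-1,2,2-trimethylcyclopentyl]phenyl acetate
Conditions: Ac2O (1.5 equiv), pyridine, cat. DMAP, CH2Cl2, rt
Reagents that add atoms: acetic anhydride, CC(=O)OC(C)=O
Why: Phenol O-acylation is chosen over a second methyl ether because the remaining OMe has all of its ortho and para carbons substituted, so masking the OH as an ester leaves no strongly activated free ring carbon for ionic bromination or self-alkylation later.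

Step 11
Reactants: 21 2-methoxy-5-methyl-3-[(1S)-1,2,2-trimethylcyclopentyl]phenyl acetate
Product: 22 5-(bromomethyl)-2-methoxy-3-[(1S)-1,2,2-trimethylcyclopentyl]phenyl acetate
Conditions: NBS (1.0 equiv), AIBN (5 mol %), PhCF3, reflux
Reagents that add atoms: N-bromosuccinimide, O=C1CCC(=O)N1Br
Why: Wohl–Ziegler bromination should pick the aryl CH3, which holds the only benzylic hydrogens in the molecule, while the acetate keeps nuclear bromination slow.

Step 12
Reactants: 20 2-methoxy-5-methyl-3-[(1S)-1,2,2-trimethylcyclopentyl]phenol (1.5 equiv); 22 benzylic bromide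
Product: 23 5-({2-hydroxy-3-methoxy-6-methyl-4-[(1S)-1,2,2-trimethylcyclopentyl]phenyl}methyl)-2-methoxy-3-[(1S)-1,2,2-trimethylcyclopentyl]phenyl acetate
Conditions: ZnBr2 (20 mol %), CH2Cl2, 0 °C → rt
Reagents that add atoms: none
Why: In this Friedel–Crafts benzylation zinc(II) ionises the para-methoxybenzyl-type bromide and the free phenol should answer at the carbon ortho to OH, because the para carbon is walled in by the quaternary cyclopentyl carbon and the methyl group, the acetylated ring of 22 is too electron-poor to self-condense, and O-benzylation is reversible under acid.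

Step 13
Reactants: 23 diarylmethane bis(methyl ether) monoacetate
Product: 24 3-({3,4-dihydroxy-5-[(1S)-1,2,2-trimethylcyclopentyl]phenyl}methyl)-4-methyl-6-[(1S)-1,2,2-trimethylcyclopentyl]benzene-1,2-diol (target)
Conditions: BBr3 (6 equiv), CH2Cl2, −78 °C → rt; then MeOH, 40 °C, under Ar
Reagents that add atoms: none
Why: Lewis-acid aryl methyl ether cleavage (boron coordination, then bromide SN2 at the methyl carbon) removes both OMe groups, the HBr/MeOH of the quench transesterifies the aryl acetate, and the two quaternary centres have no pathway for change.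

Compound list
1 | (1S,3R)-(−)-camphoric acid | OC(=O)[C@@]1(C)CC[C@@H](C(=O)O)C1(C)C | starting material
2 | dimethyl (1S,3R)-1,2,2-trimethylcyclopentane-1,3-dicarboxylate | COC(=O)[C@@]1(C)CC[C@@H](C(=O)OC)C1(C)C | intermediate
3 | (1R,3S)-3-(methoxycarbonyl)-2,2,3-trimethylcyclopentane-1-carboxylic acid | COC(=O)[C@@]1(C)CC[C@@H](C(=O)O)C1(C)C | intermediate
4 | methyl (1S,3R)-3-(chlorocarbonyl)-1,2,2-trimethylcyclopentane-1-carboxylate | COC(=O)[C@@]1(C)CC[C@@H](C(=O)Cl)C1(C)C | intermediate
5 | methyl (1S,3R)-1,2,2-trimethyl-3-{[(2-thioxopyridin-1(2H)-yl)oxy]carbonyl}cyclopentane-1-carboxylate | COC(=O)[C@@]1(C)CC[C@@H](C(=O)On2ccccc2=S)C1(C)C | intermediate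
6 | methyl (1S)-1,2,2-trimethylcyclopentane-1-carboxylate | COC(=O)[C@@]1(C)CCCC1(C)C | intermediate
7 | (1S)-1,2,2-trimethylcyclopentane-1-carboxylic acid | OC(=O)[C@@]1(C)CCCC1(C)C | intermediate
8 | 2-methylprop-1-en-1-ylmagnesium bromide | CC(C)=C[Mg]Br | starting material
9 | (1S)-1,2,2-trimethylcyclopentane-1-carbonyl chloride | ClC(=O)[C@@]1(C)CCCC1(C)C | intermediate
10 | 3-methyl-1-[(1S)-1,2,2-trimethylcyclopentyl]but-2-en-1-one | CC(C)=CC(=O)[C@@]1(C)CCCC1(C)C | intermediate
11 | potassium (1Z)-3-methyl-1-[(1S)-1,2,2-trimethylcyclopentyl]buta-1,3-dien-1-olate | [K+].[O-]/C(=C\C(C)=C)[C@@]1(C)CCCC1(C)C | intermediate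
12 | (1Z)-3-methyl-1-[(1S)-1,2,2-trimethylcyclopentyl]buta-1,3-dien-1-yl trifluoromethanesulfonate | FC(F)(F)S(=O)(=O)O/C(=C\C(C)=C)[C@@]1(C)CCCC1(C)C | intermediate
13 | trimethyl{(1Z)-3-methyl-1-[(1S)-1,2,2-trimethylcyclopentyl]buta-1,3-dien-1-yl}stannane | C[Sn](C)(C)/C(=C\C(C)=C)[C@@]1(C)CCCC1(C)C | intermediate
14 | chromium hexacarbonyl | O=C=[Cr](=C=O)(=C=O)(=C=O)(=C=O)=C=O | starting material
15 | [3-methyl-1-(1,2,2-trimethylcyclopentyl)buta-1,3-dien-1-yl]lithium, Li cis to isopropenyl (formally 1E), quaternary centre spatially unchanged (formally R because Li ranks below C) | [Li]/C(=C\C(C)=C)[C@@]1(C)CCCC1(C)C | intermediate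
16 | lithium pentacarbonyl{(2Z)-4-methyl-1-oxido-2-[(1S)-1,2,2-trimethylcyclopentyl]penta-2,4-dien-1-ylidene}chromate | [Li+].[O-]C(/C(=C\C(C)=C)[C@@]1(C)CCCC1(C)C)=[Cr](=C=O)(=C=O)(=C=O)(=C=O)=C=O | intermediate
17 | pentacarbonyl{(2Z)-1-methoxy-4-methyl-2-[(1S)-1,2,2-trimethylcyclopentyl]penta-2,4-dien-1-ylidene}chromium(0) | COC(/C(=C\C(C)=C)[C@@]1(C)CCCC1(C)C)=[Cr](=C=O)(=C=O)(=C=O)(=C=O)=C=O | intermediate
18 | (3Z)-2-methoxy-5-methyl-3-[(1S)-1,2,2-trimethylcyclopentyl]hexa-1,3,5-trien-1-one bound to tetracarbonylchromium | COC(=C=O)/C(=C\C(C)=C)[C@@]1(C)CCCC1(C)C.O=C=[Cr](=C=O)(=C=O)=C=O | intermediate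
19 | 2-methoxy-5-methyl-3-[(1S)-1,2,2-trimethylcyclopentyl]cyclohexa-2,4-dien-1-one | COC1=C([C@@]2(C)CCCC2(C)C)C=C(C)CC1=O | intermediate
20 | 2-methoxy-5-methyl-3-[(1S)-1,2,2-trimethylcyclopentyl]phenol | COc1c(O)cc(C)cc1[C@@]1(C)CCCC1(C)C | intermediate
21 | 2-methoxy-5-methyl-3-[(1S)-1,2,2-trimethylcyclopentyl]phenyl acetate | COc1c(OC(C)=O)cc(C)cc1[C@@]1(C)CCCC1(C)C | intermediate
22 | 5-(bromomethyl)-2-methoxy-3-[(1S)-1,2,2-trimethylcyclopentyl]phenyl acetate | COc1c(OC(C)=O)cc(CBr)cc1[C@@]1(C)CCCC1(C)C | intermediate
23 | 5-({2-hydroxy-3-methoxy-6-methyl-4-[(1S)-1,2,2-trimethylcyclopentyl]phenyl}methyl)-2-methoxy-3-[(1S)-1,2,2-trimethylcyclopentyl]phenyl acetate | Cc1cc([C@@]2(C)CCCC2(C)C)c(OC)c(O)c1Cc1cc(OC(C)=O)c(OC)c([C@@]2(C)CCCC2(C)C)c1 | intermediate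
24 | 3-({3,4-dihydroxy-5-[(1S)-1,2,2-trimethylcyclopentyl]phenyl}methyl)-4-methyl-6-[(1S)-1,2,2-trimethylcyclopentyl]benzene-1,2-diol | Cc1cc([C@@]2(C)CCCC2(C)C)c(O)c(O)c1Cc1cc(O)c(O)c([C@@]2(C)CCCC2(C)C)c1 | target

Total step count: 13. Longest linear sequence: 13 (steps 1–9, then 10, 11, 12, 13; step 12 draws its second partner from step 9).

Steps most likely to fail

Step 9. Photodecomposition of the complex may outrun CO insertion. Ring closure may also stall at room temperature, because the cyclopentyl and methoxy groups are pressed together in the planar transition state. The fallback makes the same ketene without metal and closes it thermally. Setting out from stannane 13, dienyllithium 15 (MeLi, THF, −78 °C) is added to ethyl glyoxylate to give the α-hydroxy ester F1 as an inconsequential epimer mixture. MeI/Ag2O converts it into the α-methoxy ester F2. LiOH in aqueous THF gives the α-methoxy acid F3, and oxalyl chloride gives the α-methoxy acid chloride F4. Et3N in warm toluene then dehydrochlorinates F4 to the free methoxy(dienyl)ketene F5. This undergoes the 6π closure through dienone 19 and comes back to the route at phenol 20.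

Step 7. Transmetalation from the ditin to a crowded alkenylpalladium may be slow, so that reduction, homocoupling or erosion of the alkene geometry takes over, and the later tin–lithium exchange at a shielded tin is exposed to the same crowding. The fallback reverses the polarity of the chromium–carbon bond formation. Setting out from triflate 12, palladium-catalysed hydroxycarbonylation (Pd(OAc)2, dppf, CO, H2O, Et3N, DMF), in which only the small CO has to reach the metal, gives the (Z)-dienoic acid F6. The neutral chlorinating agent 1-chloro-N,N,2-trimethylprop-1-en-1-amine gives the dienoyl chloride F7. Separately, 14 is reduced with potassium graphite to dipotassium pentacarbonylchromate F8. Acylation of F8 by F7 gives the potassium acylchromate F9, and MeOTf brings the material back to the route at complex 17.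

Step 12. Ionisation may be sluggish because the flanked methoxy group is twisted out of conjugation. O-alkylation may then persist, or the acid may start to strip the tert-alkyl group from the activated ring. The fallback replaces electrophilic substitution with a site-defined cross-coupling. Setting out from phenol 20, NBS in MeCN at 0 °C gives the ortho-bromophenol F10, and Ac2O/pyridine gives the bromoaryl acetate F11. Bromide 22 is inserted with Zn dust/LiCl in THF to give the benzylzinc bromide F12. Negishi coupling of F11 with F12 (Pd(OAc)2, SPhos, THF, 50 °C) gives the diarylmethane diacetate F13. The conditions of step 13 convert F13 directly into target 24.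

Further compounds
F1 | step 9 | ethyl (3Z)-2-hydroxy-5-methyl-3-[(1S)-1,2,2-trimethylcyclopentyl]hexa-3,5-dienoate (C2 epimers) | CCOC(=O)C(O)/C(=C\C(C)=C)[C@@]1(C)CCCC1(C)C
F2 | step 9 | ethyl (3Z)-2-methoxy-5-methyl-3-[(1S)-1,2,2-trimethylcyclopentyl]hexa-3,5-dienoate (C2 epimers) | CCOC(=O)C(OC)/C(=C\C(C)=C)[C@@]1(C)CCCC1(C)C
F3 | step 9 | (3Z)-2-methoxy-5-methyl-3-[(1S)-1,2,2-trimethylcyclopentyl]hexa-3,5-dienoic acid (C2 epimers) | OC(=O)C(OC)/C(=C\C(C)=C)[C@@]1(C)CCCC1(C)C
F4 | step 9 | (3Z)-2-methoxy-5-methyl-3-[(1S)-1,2,2-trimethylcyclopentyl]hexa-3,5-dienoyl chloride (C2 epimers) | ClC(=O)C(OC)/C(=C\C(C)=C)[C@@]1(C)CCCC1(C)C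
F5 | step 9 | metal-free (3Z)-2-methoxy-5-methyl-3-[(1S)-1,2,2-trimethylcyclopentyl]hexa-1,3,5-trien-1-one | COC(=C=O)/C(=C\C(C)=C)[C@@]1(C)CCCC1(C)C
F6 | step 7 | (2Z)-4-methyl-2-[(1S)-1,2,2-trimethylcyclopentyl]penta-2,4-dienoic acid | OC(=O)/C(=C\C(C)=C)[C@@]1(C)CCCC1(C)C
F7 | step 7 | (2Z)-4-methyl-2-[(1S)-1,2,2-trimethylcyclopentyl]penta-2,4-dienoyl chloride | ClC(=O)/C(=C\C(C)=C)[C@@]1(C)CCCC1(C)C
F8 | step 7 | dipotassium pentacarbonylchromate(2−) | [K+].[K+].O=C=[Cr-2](=C=O)(=C=O)(=C=O)=C=O
F9 | step 7 | potassium pentacarbonyl{(2Z)-4-methyl-1-oxido-2-[(1S)-1,2,2-trimethylcyclopentyl]penta-2,4-dien-1-ylidene}chromate | [K+].[O-]C(/C(=C\C(C)=C)[C@@]1(C)CCCC1(C)C)=[Cr](=C=O)(=C=O)(=C=O)(=C=O)=C=O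
F10 | step 12 | 2-bromo-6-methoxy-3-methyl-5-[(1S)-1,2,2-trimethylcyclopentyl]phenol | COc1c(O)c(Br)c(C)cc1[C@@]1(C)CCCC1(C)C
F11 | step 12 | 2-bromo-6-methoxy-3-methyl-5-[(1S)-1,2,2-trimethylcyclopentyl]phenyl acetate | COc1c(OC(C)=O)c(Br)c(C)cc1[C@@]1(C)CCCC1(C)C
F12 | step 12 | {3-acetoxy-4-methoxy-5-[(1S)-1,2,2-trimethylcyclopentyl]benzyl}zinc bromide | COc1c(OC(C)=O)cc(C[Zn]Br)cc1[C@@]1(C)CCCC1(C)C
F13 | step 12 | 2-({3-acetoxy-4-methoxy-5-[(1S)-1,2,2-trimethylcyclopentyl]phenyl}methyl)-6-methoxy-3-methyl-5-[(1S)-1,2,2-trimethylcyclopentyl]phenyl acetate | Cc1cc([C@@]2(C)CCCC2(C)C)c(OC)c(OC(C)=O)c1Cc1cc(OC(C)=O)c(OC)c([C@@]2(C)CCCC2(C)C)c1
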